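**Retrosynthetic overview**

1. Target 16 ⇐ aryl silyl ether 15 ⇐ Evans–Tishchenko union of the syn-β-hydroxy enone 11 with aryl aldehyde 13; this sets C6 and places the aroyl group on O-8.
2. 11 ⇐ ten-membered 2-isopropyl-1,3-diketone 10 by enantioselective mono-reduction with dynamic kinetic resolution (sets C8 and C7).
3. 10 ⇐ two-carbon ring expansion of the eight-membered dienone 3: ketene [2+2] on its silyl enol ether 4, then retro-aldol opening of the cyclobutanone (C7–C8 inserted between C6 and C9).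
4. 3 ⇐ key step: one-step desymmetrising allylic C–H oxidation of C2-symmetric 1,5-dimethylcycloocta-1,5-diene 1 (isoprene dimer), which already holds both Z-trisubstituted alkenes and ten of the fifteen skeletal carbons.
5. Ring order: eight-membered ring (bought) → fused four/eight bicycle 7 → ten-membered ring 10; no macrocyclisation; the arene arrives intact in step 7.

Assumption: the target is taken exactly as drawn, i.e. the (Z,Z)-germacra-1(10),4-diene with 6R,7R,8R; atom labels C1–C10 in the Why lines are germacrane positions (ring C1=C10(Me)–C9–C8(OAr)–C7(i-Pr)–C6(OH)–C5=C4(Me)–C3–C2), and commercial 1 (which contains some 1,6-dimethyl isomer) is fractionally distilled before use.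

**Route**

Step 1
Reactants: 1 (1Z,5Z)-1,5-dimethylcycloocta-1,5-diene
Product: 3 (2Z,6Z)-3,7-dimethylcycloocta-2,6-dien-1-one, via allylic tert-butyl peroxide 2 (not isolated)
Conditions: t-BuOOH (3 equiv, decane solution), Rh2(cap)4 [dirhodium tetrakis(caprolactamate), Rh2(C6H10NO)4] 0.5 mol%, K2CO3, CH2Cl2, 25 °C; stopped near 60% conversion, 1 recycled
Reagents that add atoms: tert-butyl hydroperoxide, CC(C)(C)OO
Why: Allylic C–H oxidation (Kharasch-type radical oxidation with Rh2(cap)4/t-BuOOH) breaks the C2 symmetry, because t-BuOO• abstracts H from a ring CH2 next to a =CH terminus to give the more substituted allyl radical, which is trapped at its secondary end as peroxide 2 and collapses to the β-methyl enone; the new carbonyl deactivates its own half of the ring, so the second, skipped alkene survives, and no stereocentre is formed.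

Step 2
Reactants: 3 (2Z,6Z)-3,7-dimethylcycloocta-2,6-dien-1-one
Product: 4 [(1E,3Z,7Z)-3,7-dimethylcycloocta-1,3,7-trien-1-yl]oxy(trimethyl)silane (all ring double bonds cis within the ring)
Conditions: LiN(i-Pr)2 (LDA), THF, −78 °C; Me3SiCl, −78 → 0 °C; pentane work-up, used at once
Reagents that add atoms: chlorotrimethylsilane, C[Si](C)(C)Cl
Why: Kinetic α′-deprotonation of the doubly activated CH2 (between C=O and the skipped alkene, C9) followed by O-silylation gives the silyl enol ether regiospecifically toward C9 without creating a stereocentre; the cycloocta-1,3,5-triene unit is kept cold to avoid 6π-electrocyclisation.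

Step 3
Reactants: 4 [(1E,3Z,7Z)-3,7-dimethylcycloocta-1,3,7-trien-1-yl]oxy(trimethyl)silane; 5 2-bromo-3-methylbutanoyl bromide
Product: 7 (2Z,6Z)-10-bromo-3,7-dimethyl-10-(propan-2-yl)-1-[(trimethylsilyl)oxy]bicyclo[6.2.0]deca-2,6-dien-9-one (racemic; cis-fused; both C10 epimers), via bromo(isopropyl)ketene 6 (not isolated)
Conditions: Et3N (slow addition), hexane, 0 → 25 °C
Reagents that add atoms: none
Why: Thermal [2+2] cycloaddition of a haloketene with a silyl enol ether (Brady-type ketene cycloaddition) joins the ketene carbonyl carbon to the nucleophilic enol β-carbon (C9) and the C(Br)(i-Pr) carbon to the silyloxy carbon (C6), giving the cis-fused 3-silyloxycyclobutanone as a racemate, none of whose stereocentres survives step 4.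

Step 4
Reactants: 7 (2Z,6Z)-10-bromo-3,7-dimethyl-10-(propan-2-yl)-1-[(trimethylsilyl)oxy]bicyclo[6.2.0]deca-2,6-dien-9-one
Product: 10 (4Z,8Z)-5,9-dimethyl-2-(propan-2-yl)cyclodeca-4,8-diene-1,3-dione, via debrominated silyl ether 8 (not isolated), via hydroxycyclobutanone 9 (not isolated)
Conditions: Zn dust, AcOH, THF, 0 °C; filter; K2CO3 (0.2 equiv), MeOH, 0 °C; aq. NH4Cl
Reagents that add atoms: none
Why: Zinc reduction of the α-bromo ketone and then desilylation trigger a strain-driven retro-aldol opening of the 3-hydroxycyclobutanone (De Mayo-type two-carbon ring expansion) that cleaves the ring-fusion C6–C9 bond, because this releases the allyl-conjugated enolate, so C7–C8 ends up inserted between C6 and C9 and C7 is formed as a labile, enolisable centre.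

Step 5
Reactants: 10 (4Z,8Z)-5,9-dimethyl-2-(propan-2-yl)cyclodeca-4,8-diene-1,3-dione
Product: 11 (2Z,6Z,9R,10S)-9-hydroxy-3,7-dimethyl-10-(propan-2-yl)cyclodeca-2,6-dien-1-one
Conditions: NADPH-dependent ketoreductase (KRED, panel hit selected for the 9R,10S product), NADP+ (cat.), i-PrOH (10 vol%), KH2PO4/K2HPO4 buffer pH 7.0, 30 °C
Reagents that add atoms: none
Why: Enzymatic ketone reduction with dynamic kinetic resolution: C7–H of the 1,3-diketone racemises through the enol at pH 7 while the ketoreductase reduces only the non-conjugated C8 carbonyl of one C7 epimer from one face, which sets C8 (R) and the syn C7 centre and leaves the conjugated C6 ketone untouched.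

Step 6
Reactants: 12 4-hydroxybenzaldehyde
Product: 13 4-[(tert-butyldimethylsilyl)oxy]benzaldehyde
Conditions: t-BuMe2SiCl, imidazole, DMF, 25 °C
Reagents that add atoms: tert-butyl(chloro)dimethylsilane, CC(C)(C)[Si](C)(C)Cl
Why: Imidazole-promoted O-silylation masks the phenol so that it cannot quench the samarium alkoxide catalyst of step 7.

Step 7
Reactants: 11 (2Z,6Z,9R,10S)-9-hydroxy-3,7-dimethyl-10-(propan-2-yl)cyclodeca-2,6-dien-1-one; 13 4-[(tert-butyldimethylsilyl)oxy]benzaldehyde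
Product: 15 (1R,3Z,7Z,9R,10R)-9-hydroxy-3,7-dimethyl-10-(propan-2-yl)cyclodeca-3,7-dien-1-yl 4-[(tert-butyldimethylsilyl)oxy]benzoate, via hemiacetal 14 (not isolated)
Conditions: SmI2 (0.3 equiv), 13 (4 equiv), THF, −10 °C
Reagents that add atoms: none
Why: Evans–Tishchenko reduction: the C8 alkoxide adds to the aryl aldehyde and the hemiacetal, bound to trivalent samarium, delivers hydride intramolecularly to the C6 ketone through a chair-like six-membered transition state, which sets C6 (R) anti to the C8 oxygen and leaves the aroyl group on O-8 with the new C6 hydroxyl free.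

Step 8
Reactants: 15 (1R,3Z,7Z,9R,10R)-9-hydroxy-3,7-dimethyl-10-(propan-2-yl)cyclodeca-3,7-dien-1-yl 4-[(tert-butyldimethylsilyl)oxy]benzoate
Product: 16 (1R,3Z,7Z,9R,10R)-9-hydroxy-3,7-dimethyl-10-(propan-2-yl)cyclodeca-3,7-dien-1-yl 4-hydroxybenzoate
Conditions: Bu4NF, AcOH, THF, 0 °C
Reagents that add atoms: none
Why: Fluoride cleavage of the aryl silyl ether (desilylation), buffered with AcOH to suppress 1,3-acyl migration, leaves the secondary ester, the allylic alcohol and both alkenes untouched and affects no stereocentre.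

**Compound list**

1 | (1Z,5Z)-1,5-dimethylcycloocta-1,5-diene | C/C1=C/CC/C(C)=C\CC1 | starting material
2 | tert-butyl (2Z,6Z)-3,7-dimethylcycloocta-2,6-dien-1-yl peroxide (racemic) | C/C1=C/C(OOC(C)(C)C)C/C(C)=C\CC1 | intermediate
3 | (2Z,6Z)-3,7-dimethylcycloocta-2,6-dien-1-one | C/C1=C/C(=O)C/C(C)=C\CC1 | intermediate
4 | [(1E,3Z,7Z)-3,7-dimethylcycloocta-1,3,7-trien-1-yl]oxy(trimethyl)silane | C/C1=C/C(O[Si](C)(C)C)=C\C(C)=C/CC1 | intermediate
5 | 2-bromo-3-methylbutanoyl bromide (racemic) | CC(C)C(Br)C(=O)Br | starting material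
6 | 2-bromo-3-methylbut-1-en-1-one (bromo(isopropyl)ketene) | CC(C)C(Br)=C=O | intermediate
7 | (2Z,6Z)-10-bromo-3,7-dimethyl-10-(propan-2-yl)-1-[(trimethylsilyl)oxy]bicyclo[6.2.0]deca-2,6-dien-9-one (racemic, cis-fused, both C10 epimers; one enantiomer drawn) | C/C1=C/[C@@]2(O[Si](C)(C)C)C(Br)(C(C)C)C(=O)[C@H]2/C(C)=C\CC1 | intermediate
8 | (2Z,6Z)-3,7-dimethyl-10-(propan-2-yl)-1-[(trimethylsilyl)oxy]bicyclo[6.2.0]deca-2,6-dien-9-one (racemic, cis-fused) | C/C1=C/[C@@]2(O[Si](C)(C)C)C(C(C)C)C(=O)[C@H]2/C(C)=C\CC1 | intermediate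
9 | (2Z,6Z)-1-hydroxy-3,7-dimethyl-10-(propan-2-yl)bicyclo[6.2.0]deca-2,6-dien-9-one (racemic, cis-fused) | C/C1=C/[C@@]2(O)C(C(C)C)C(=O)[C@H]2/C(C)=C\CC1 | intermediate
10 | (4Z,8Z)-5,9-dimethyl-2-(propan-2-yl)cyclodeca-4,8-diene-1,3-dione (C2 labile) | C/C1=C/C(=O)C(C(C)C)C(=O)C/C(C)=C\CC1 | intermediate
11 | (2Z,6Z,9R,10S)-9-hydroxy-3,7-dimethyl-10-(propan-2-yl)cyclodeca-2,6-dien-1-one | C/C1=C/C(=O)[C@@H](C(C)C)[C@H](O)C/C(C)=C\CC1 | intermediate
12 | 4-hydroxybenzaldehyde | O=Cc1ccc(O)cc1 | starting material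
13 | 4-[(tert-butyldimethylsilyl)oxy]benzaldehyde | O=Cc1ccc(O[Si](C)(C)C(C)(C)C)cc1 | intermediate
14 | {4-[(tert-butyldimethylsilyl)oxy]phenyl}{[(1R,3Z,7Z,10S)-3,7-dimethyl-9-oxo-10-(propan-2-yl)cyclodeca-3,7-dien-1-yl]oxy}methanol (present as its samarium alkoxide; hemiacetal carbon undefined) | C/C1=C/C(=O)[C@@H](C(C)C)[C@H](OC(O)c2ccc(O[Si](C)(C)C(C)(C)C)cc2)C/C(C)=C\CC1 | intermediate
15 | (1R,3Z,7Z,9R,10R)-9-hydroxy-3,7-dimethyl-10-(propan-2-yl)cyclodeca-3,7-dien-1-yl 4-[(tert-butyldimethylsilyl)oxy]benzoate | C/C1=C/[C@@H](O)[C@@H](C(C)C)[C@H](OC(=O)c2ccc(O[Si](C)(C)C(C)(C)C)cc2)C/C(C)=C\CC1 | intermediate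
16 | (1R,3Z,7Z,9R,10R)-9-hydroxy-3,7-dimethyl-10-(propan-2-yl)cyclodeca-3,7-dien-1-yl 4-hydroxybenzoate | C/C1=C/[C@@H](O)[C@@H](C(C)C)[C@H](OC(=O)c2ccc(O)cc2)C/C(C)=C\CC1 | target

**Step count**

Total steps: 8. Longest linear sequence: 7 (steps 1, 2, 3, 4, 5, 7, 8); step 6 is a one-step side branch.

**Three steps most likely to fail**

Step 1 (direct mono-oxidation of 1). The risks are oxidation at the wrong allylic CH2, over-oxidation of the doubly activated CH2 of 3, and base-induced conjugation of the skipped alkene. The fallback sets out from 1 and returns at 3. Epoxidation of one alkene with mCPBA (1 equiv, CH2Cl2, 0 °C) gives (4Z)-1,5-dimethyl-9-oxabicyclo[6.1.0]non-4-ene F1. PhSeNa (from PhSeSePh and NaBH4, EtOH) opens it at the secondary carbon to (5Z)-1,5-dimethyl-2-(phenylselanyl)cyclooct-5-en-1-ol F2. H2O2 oxidises this to (5Z)-2-(benzeneseleninyl)-1,5-dimethylcyclooct-5-en-1-ol F3, whose syn-elimination away from the carbinol gives the tertiary allylic alcohol (2Z,5Z)-1,5-dimethylcycloocta-2,5-dien-1-ol F4. Pyridinium chlorochromate (C5H5NH[CrO3Cl], CH2Cl2) then effects the oxidative 1,3-transposition (Babler–Dauben) to 3.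

Step 3 ([2+2] of the hindered bromo(isopropyl)ketene). The risks are a sluggish cycloaddition, ketene dimerisation and loss of the labile trienyl silyl ether. The fallback sets out from 4 and returns at 10. The far more reactive dichloroketene (Cl3CCOCl, Zn–Cu couple, Et2O) gives (2Z,6Z)-10,10-dichloro-3,7-dimethyl-1-[(trimethylsilyl)oxy]bicyclo[6.2.0]deca-2,6-dien-9-one F5. Zn/AcOH followed by K2CO3/MeOH, as in step 4, passes through (2Z,6Z)-3,7-dimethyl-1-[(trimethylsilyl)oxy]bicyclo[6.2.0]deca-2,6-dien-9-one F6 and (2Z,6Z)-1-hydroxy-3,7-dimethylbicyclo[6.2.0]deca-2,6-dien-9-one F7 to (4Z,8Z)-5,9-dimethylcyclodeca-4,8-diene-1,3-dione F8. The isopropyl group is then installed by Knoevenagel condensation with acetone (TiCl4, pyridine, THF, 0 °C), giving (4Z,8Z)-5,9-dimethyl-2-(propan-2-ylidene)cyclodeca-4,8-diene-1,3-dione F9. Conjugate reduction of this with Hantzsch ester (diethyl 2,6-dimethyl-1,4-dihydropyridine-3,5-dicarboxylate) returns 10.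

Step 5 (enzymatic dynamic kinetic resolution). The risk is that no ketoreductase accepts the ten-membered diketone with the required site, syn and facial selectivity; this is the only step that sets absolute configuration.

**Further compounds**

F1 | step 1 | (4Z)-1,5-dimethyl-9-oxabicyclo[6.1.0]non-4-ene (racemic cis-epoxide) | C[C@]12O[C@H]1CC/C(C)=C\CC2
F2 | step 1 | (5Z)-1,5-dimethyl-2-(phenylselanyl)cyclooct-5-en-1-ol (racemic, trans) | C[C@]1(O)[C@H]([Se]c2ccccc2)CC/C(C)=C\CC1
F3 | step 1 | (5Z)-2-(benzeneseleninyl)-1,5-dimethylcyclooct-5-en-1-ol (racemic, trans) | C[C@]1(O)[C@H]([Se](=O)c2ccccc2)CC/C(C)=C\CC1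
F4 | step 1 | (2Z,5Z)-1,5-dimethylcycloocta-2,5-dien-1-ol (racemic) | CC1(O)/C=C\C/C(C)=C\CC1
F5 | step 3 | (2Z,6Z)-10,10-dichloro-3,7-dimethyl-1-[(trimethylsilyl)oxy]bicyclo[6.2.0]deca-2,6-dien-9-one (racemic, cis-fused) | C/C1=C/[C@@]2(O[Si](C)(C)C)C(Cl)(Cl)C(=O)[C@H]2/C(C)=C\CC1
F6 | step 3 | (2Z,6Z)-3,7-dimethyl-1-[(trimethylsilyl)oxy]bicyclo[6.2.0]deca-2,6-dien-9-one (racemic, cis-fused) | C/C1=C/[C@@]2(O[Si](C)(C)C)CC(=O)[C@H]2/C(C)=C\CC1
F7 | step 3 | (2Z,6Z)-1-hydroxy-3,7-dimethylbicyclo[6.2.0]deca-2,6-dien-9-one (racemic, cis-fused) | C/C1=C/[C@@]2(O)CC(=O)[C@H]2/C(C)=C\CC1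
F8 | step 3 | (4Z,8Z)-5,9-dimethylcyclodeca-4,8-diene-1,3-dione | C/C1=C/C(=O)CC(=O)C/C(C)=C\CC1
F9 | step 3 | (4Z,8Z)-5,9-dimethyl-2-(propan-2-ylidene)cyclodeca-4,8-diene-1,3-dione | C/C1=C/C(=O)C(=C(C)C)C(=O)C/C(C)=C\CC1
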